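The data come from a simulation for an exercise; scatter was added.

The product of a racemate over a single-handed catalyst leans to one hand, and the lean fades as the run goes deeper. I call a substrate's depth minus the natural log of the fraction of its own charge still left.

common to all: left-handed substrate 0.13 M; right-handed substrate 0.13 M

| run | partner | precatalyst | remark | time |
|---|---|---|---|---|
| Monday's | 0.17 M | 1.3 mM | run made earlier |  |
| Saturday's | 0.39 M | 1.3 mM | run made earlier |  |
| Friday's | 0.26 M | 0.65 mM | run made earlier |  |
| flask | 0.260 M | 1.3 mM |  | 6.0 min |

| run | time / min | left-handed product / % | right-handed product / % |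
|---|---|---|---|
| Monday's | 0.500 | 1.7 | 0 |
| Monday's | 1.50 | 7.1 | 3.2 |
| Monday's | 3.00 | 13.6 | 5.9 |
| Monday's | 4.00 | 17.3 | 7.1 |
| Monday's | 6.00 | 20.7 | 9.2 |
| Saturday's | 1.33 | 18.8 | 8.1 |
| Saturday's | 2.50 | 28.8 | 13.6 |
| Saturday's | 4.00 | 34.6 | 17.5 |
| Saturday's | 5.00 | 36.9 | 19.0 |
| Saturday's | 6.00 | 38.2 | 20.4 |
| Friday's | 0.500 | 1.4 | 0.3 |
| Friday's | 0.833 | 3.1 | 1.7 |
| Friday's | 1.50 | 8.3 | 2.8 |
| Friday's | 3.00 | 16.5 | 6.8 |
| Friday's | 6.00 | 24.3 | 11.0 |

(scatter of a reading: 0.3 percentage points)

- free catalyst is single-handed; left-handed substrate and right-handed substrate are mirror images of each other, charged as a racemate, each of them at the stated concentration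
- the analysis behind the earlier runs scatters by 0.3 percentage points, standard deviation
- an excess is below zero if the other one leads

* excess of left-handed product over right-handed product in the product at 40 s
* excess of left-handed product over right-handed product in the product at 6.0 min
* part of the left-handed substrate and right-handed substrate charged together that has reacted at 6.0 min

Both substrates meet the same partner and the same catalyst, so by hand I expected the ratio of their depths to stay put whichever setting I turned. Turning up the partner should deepen both. At 6.00 min, the right-handed depth went from 0.203 in Monday's run at 0.17 M to 0.524 in Saturday's at 0.39 M, while the ratio read 2.63 and 2.75.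

Interpolating on the partner gave the flask a right-handed depth of 0.335. Cutting the precatalyst should lower depth in proportion, but Friday's run at 0.65 mM reached 0.248, a factor 1.35 for a factor 2.00 in charge. Its ratio read 2.68.

I took the mean as the selectivity factor s, left-handed depth over right-handed depth: 2.69. The first product then has an excess of s less one over s plus one, 45.8%, my figure for 40 s. At 6.0 min, my depth left 71.6% of the right-handed charge and 40.7% of the left-handed, so 43.9% had reacted, at an excess of 35.2%.

The forecast said 45%, 36% and 42.5%, a little below me on the part reacted, and like me it held that “the selectivity is constant”. The flask gave 45.3%, 35.7% and 44.1%.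

    partner + free catalyst + left-handed substrate → free catalyst + left-handed product (k = 41.0 L² mol⁻² s⁻¹)
    partner + free catalyst + right-handed substrate → free catalyst + right-handed product (k = 15.0 L² mol⁻² s⁻¹)
    free catalyst → spent catalyst A (k = 1.30 × 10⁻⁵ s⁻¹)
    2 free catalyst → spent catalyst B (k = 12.0 L mol⁻¹ s⁻¹)
    partner + precatalyst → free catalyst + spent reagent (k = 0.0390 L mol⁻¹ s⁻¹)

Both product steps carry the same free catalyst and partner, though by 6.00 min free catalyst stood at 16.3% of the catalyst charged and spent catalyst B at 76.3%. The flask's 72% of right-handed charge, raised to the power s, gives 40.8%, and 40% of the left-handed stood there.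

With 0.65 M of partner, the same flask's 40% of right-handed charge gives 8.50% left-handed and an excess of 20.8%. It computed 8.1% and 20.9%.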